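The earlier runs and the new flask are simulated for an exercise, and the scatter is random.

You can begin with an easy step: count the Z that conversion itself has taken by the moment you look.

in all of them: L 1.3 M; E 1.3 M; Z 1.04 M

| run | G | remark |
|---|---|---|
| autumn | 0.87 mM | run made earlier |
| dusk | 2 mM | run made earlier |
| flask | 1.3 mM |  |

- autumn (time / d: Q / %, L / %): 0.167: 6.3, 43.3; 0.500: 13.2, 37.8; 0.833: 17.0, 33.6; 1.25: 20.5, 29.6; 1.67: 22.9, 27.2; 2.50: 25.6, 24.2; 3.00: 26.3, 23.0
- dusk (time / d: Q / %, L / %): 0.417: 20.4, 30.3; 0.833: 25.8, 24.0; 1.25: 29.1, 21.2; 1.67: 31.4, 18.9; 2.00: 32.0, 18.2; 2.50: 33.1, 17.3; 3.00: 34.4, 15.6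

(standard deviation of a reading: 0.5 percentage points)

- apparent order in G when 10% of the L and E together are converted (percent change of the rate of making Q for one percent more G charged)
- apparent order in Z when 10% of the L and E together are converted (percent change of the rate of making Q for one percent more Z charged)

In the flask each L or E converted takes one Z, and Z is the limiting reagent. At 10% conversion, therefore, conversion itself has taken 0.260 M of Z:

stretch = 1.04 M / (1.04 M − 0.260 M) = 1.333

This stretch, [Z] charged over [Z] left by conversion at the moment you look, is the percent gain in [Z] at that moment for one percent more on the charge, at the same conversion. If the rate of making Q is first order in [Z], the stretch is the order in Z.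

Is one number enough? It says nothing about time, so test it on the runs. The dusk run reads 20.4% of Q at 0.417 d and the autumn run reads 20.5% at 1.25 d, so the dusk run gets there sooner, by a factor of 3.00 for 2.30 times the G:

time exponent = ln(3.00) / ln(2.30) = 1.32

This is a reading, taken at higher conversion and with the scatter of the readings. If something fades on a clock of its own, a faster flask arrives earlier and catches more of it, and I assume the same for more Z as for more G. So I take about 1.32 in G and, adding the excess of that reading over first order to the stretch, 1.65 in Z. The figure for Z is a guess, since no earlier run changes the charge of Z.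

The forecast is lower than my reckoning on both, at 1.1 and 1.3, holding at this point that “little Z has been lost”.

The flask gives 1.3 in G and 1.6 in Z.

    Z + G + L → G + Q (k = 50.0 L² mol⁻² h⁻¹)
    Z + G + E → G + D (k = 0.670 L² mol⁻² h⁻¹)
    2 Z → J (k = 0.00640 L mol⁻¹ h⁻¹)
    G ⇌ X (K = 0.680, k = 0.110 h⁻¹)

The fit of the main steps alone gives 1.33 in Z, close to the stretch. The stretch also prices Q in Z: each 10% of conversion costs 25.0% of the charge of Z. The dusk run has the same charges of L, E and Z, so its last reading of Q, 34.4%, stands for about 85.9% of its charge of Z.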